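Decide first how this flask ends, and judge that by the balance of the charged substrate (the mass balance).

| flask | substrate | remark | time |
|---|---|---|---|
| ochre | 10 mM | the very flask that is asked about, followed so far |  |
| blue | 5 mM | run made earlier |  |
| flask | 10 mM |  | 10 min |

ochre run (percent of the substrate charged)

| time / s | target / % | isomer of the product / % |
|---|---|---|
| 25.0 | 5.6 | 7.5 |
| 50.0 | 5.3 | 14.2 |
| 80.0 | 7.6 | 17.6 |
| 90.0 | 7.5 | 19.1 |
| 120 | 6.9 | 20.5 |

blue run (percent of the substrate charged)

| time / min | target / % | isomer of the product / % |
|---|---|---|
| 0.833 | 5.9 | 13.7 |
| 1.50 | 6.7 | 17.7 |
| 3.00 | 7.1 | 23.1 |
| 5.00 | 7.8 | 22.0 |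
| 10.0 | 7.0 | 23.6 |

(each reading ± 0.5 percentage points)

- the state of affairs at 10 min: stopped, and by what, or still going (forward and back rates have come level / all of the substrate has reacted / it is still moving)
- amount of target at 10 min, in percent of the substrate charged
- amount of isomer of the product at 10 min, in percent of the substrate charged

- the numbers in the tables scatter with a standard deviation of 0.5 percentage points
- the reaction counts as stopped when no species that holds the substrate changes by six tenths of a point or more over the second half of the time

1. Compare the two runs at equal time: ochre at 50.0 s gives target 5.3% and isomer of the product 14.2%, and blue at 0.833 min gives 5.9% and 13.7%. These pairs differ by about the scatter of 0.5 percentage points, so take percent yields as independent of the charge and let blue stand in for later times in the flask charged with 10 mM.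

2. Draw the start from ochre: at 25.0 s the isomer stands at 7.5%, a slope of 0.180 min⁻¹ in fractions of the charge, and target already stands at 5.6%.

3. Draw the level by averaging the blue readings from 3.00 min onward, which gives target 7.30% and isomer 22.9%.

4. Carry the starting slope straight up to the isomer level to place the knee at 1.27 min; the asked 10 min is later than that, so take these levels as the answers for the flask charged with 10 mM.

5. Write the balance: call the gap the part of the charge found in neither target nor isomer once both stand level, which is 69.8%. The gap is larger than the two levels together, yet the curves stand still, so commit to a stop with forward and back rates level, an equilibrium.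

The forecast says: forward and back rates have come level, with target 7.3% and isomer 23%, on the ground that “The substrate is not exhausted, which points to equilibrium”.

The flask charged with 10 mM shows at 10 min: forward and back rates have come level, with target 7.95% and isomer 23.1%.

    substrate ⇌ target (K = 0.980, k = 0.0630 s⁻¹)
    target ⇌ isomer of the product (K = 2.90, k = 0.130 s⁻¹)
    substrate ⇌ dormant form (K = 7.50, k = 2.30 s⁻¹)

Use the gap again. The flask charged with 10 mM leaves 69.0% at 10.0 min, held as substrate 8.1% and dormant form 60.9%. Now take the neighbouring flask, charged with 2.5 mM and read at the same time: its target 7.95% and isomer 23.1% leave a gap of 69.0%, of which 8.1% is substrate and 60.9% is dormant form.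

The readings come from a simulation for substances that don't exist; scatter was added.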